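Cuts, in retrosynthetic order: (a) CH3–C(OH) on the five-membered ring; (b) CH2 linker–C4 of the six-membered ring; (c) in one operation, ring C–isopropenyl and ring C–CH2 linker on the cyclopentane; (d) C1–C2 and C4–C5 of the six-membered ring, leading back to a methyl(prenyl)malonate and 5-methylhexane-2,4-dione.
Enabling feature: around the cyclopentane, the CH bearing isopropenyl, the CH bearing the linker (trans to it) and the C(CH3)OH carbon are consecutive, matching C3, C2 and C1 of cyclopent-2-enone.
Forward order: the purchased five-membered ring receives both side-chain bonds in one flask (fragment A, steps 1–3). The six-membered ring is closed by a Dieckmann-type Claisen condensation (fragment B, steps 4–8). The fragments are joined by elimination/Michael addition (step 9), and the methyl carbinol is made last (step 10).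
Stereochemistry: the isopropenyl carbon comes from the chiral ligand on copper. The neighbouring CH is set trans by anti capture of the enolate, erased on amine loss, and re-set trans by equilibrating protonation in step 9. The carbinol comes from methyl attack anti to the C2 side chain. The quaternary C(CH3)(prenyl) comes from enzymatic desymmetrisation of a prochiral malonate, whose two carboxyl carbons then enter the ring in a fixed order.

Key step: step 2

Assumption 1: the hand of ligand L* (the phosphite formed from (R,R)-TADDOL and 2-tert-butyl-6-(diphenylphosphanyl)phenol) that gives the 3R adduct is assigned by analogy with six-membered enones and would be confirmed on the first batch; both hands of TADDOL are sold.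
Assumption 2: pig liver esterase is taken to cleave the pro-S ester of the prenylated methylmalonate, the sense it shows for 2-methylmalonates whose second chain has five or more carbons; the configuration of the half-ester would be checked before use.
Assumption 3: all triketones are drawn and named in the dienol tautomer of the target SMILES, and CIP labels refer to that tautomer.

Step 1
Reactants: 1 2-bromopropene
Product: 2 isopropenylmagnesium bromide (titrated solution in 2-MeTHF)
Conditions: Mg turnings, I2 (crystal), 2-MeTHF, 35–40 °C
Reagents that add atoms: magnesium, [Mg]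
Why: Insertion of magnesium into the vinylic C–Br bond (Grignard reagent formation) is routine for 2-bromopropene, and preparation in 2-MeTHF supplies the reagent in the solvent best suited to the copper catalysis of step 2.

Step 2
Reactants: 2 isopropenylmagnesium bromide; 3 cyclopent-2-en-1-one; 4 N,N-dimethylmethyleneiminium iodide
Product: 6 (2R,3R)-2-[(dimethylamino)methyl]-3-(prop-1-en-2-yl)cyclopentan-1-one, via bromomagnesium enolate 5 (not isolated)
Conditions: CuBr·SMe2 (5 mol %), L* (6 mol %), 2-MeTHF, −78 °C, 2 added slowly to 3; then solid 4 (1.5 equiv), CH2Cl2 co-solvent, −78 °C → rt; acid–base extraction, no silica gel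
Reagents that add atoms: none
Why: The ligated monovalent copper bromide is transmetallated by 2, binds the C2=C3 bond of 3 as a π-complex, adds oxidatively at C3 to a trivalent copper intermediate and forms the C3–isopropenyl bond by reductive elimination, leaving the bromomagnesium enolate 5, whose C2 then attacks the iminium carbon of 4 (Mannich reaction) to form the C2–CH2 bond. The closest known reaction type is the copper-catalysed enantioselective conjugate addition of Grignard reagents to cyclic enones with one-pot capture of the magnesium enolate by iminium, onium or carbonyl electrophiles. No ring is closed, since both new bonds are exocyclic to the purchased five-membered ring. C3 is set by the chiral P,P-ligand, which lets copper bind only one face of the flat enone, and C2 is set by approach of 4 anti to the isopropenyl group just installed, with the α-position also free to relax to the more stable trans isomer. The step needs 1,4- over 1,2-addition, which the unsubstituted β-carbon of 3, the soft ligated copper species, the low temperature and the slow addition of 2 secure, and it needs aminomethylation at C2 and not at C5, which the substrate secures because the enolate double bond is created between C1 and C2 and is consumed before proton transfer can move it.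

Step 3
Reactants: 6 (2R,3R)-2-[(dimethylamino)methyl]-3-(prop-1-en-2-yl)cyclopentan-1-one
Product: 7 N,N,N-trimethyl-1-[(1R,5R)-2-oxo-5-(prop-1-en-2-yl)cyclopentyl]methanaminium iodide
Conditions: MeI (1.5 equiv), Et2O, 0 °C → rt; filtration, recrystallisation
Reagents that add atoms: iodomethane, CI
Why: Menshutkin quaternisation of the unhindered tertiary amine is fast and neutral, leaves ketone, alkene and stereocentres untouched, and gives a crystalline salt whose NMe3 group leaves at room temperature and, unlike dimethylamine, cannot condense with the triketone partner.

Step 4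
Reactants: 8 dimethyl 2-methylpropanedioate (dimethyl methylmalonate); 9 1-bromo-3-methylbut-2-ene (prenyl bromide)
Product: 10 dimethyl 2-methyl-2-(3-methylbut-2-en-1-yl)propanedioate
Conditions: K2CO3, DMF, rt
Reagents that add atoms: none
Why: In this malonic ester alkylation the carbonate-generated enolate of 8 displaces bromide from the primary allylic halide by SN2, and the product remains achiral because its two ester groups are enantiotopic.

Step 5
Reactants: 10 dimethyl 2-methyl-2-(3-methylbut-2-en-1-yl)propanedioate
Product: 11 (2R)-2-(methoxycarbonyl)-2,5-dimethylhex-4-enoic acid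
Conditions: pig liver esterase, phosphate buffer pH 7.5, DMSO (20 vol %), 25 °C, pH-stat with 1 M NaOH; then cold HCl to pH 2, extraction
Reagents that add atoms: water, O
Why: In this enzymatic desymmetrisation of a prochiral 2,2-disubstituted dimethyl malonate the esterase places methyl and prenyl in pockets of different size and hydrolyses only the pro-S ester, which sets the quaternary centre as R, and the carboxylate formed is no longer a substrate, so the second ester survives.

Step 6
Reactants: 11 (2R)-2-(methoxycarbonyl)-2,5-dimethylhex-4-enoic acid
Product: 12 methyl (2S)-2-(chlorocarbonyl)-2,5-dimethylhex-4-enoate (same spatial arrangement, label changed because COCl outranks CO2Me)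
Conditions: 1-chloro-N,N,2-trimethylprop-1-en-1-amine (1.1 equiv), CH2Cl2, 0 °C → rt; concentrated and used crude
Reagents that add atoms: 1-chloro-N,N,2-trimethylprop-1-en-1-amine, CC(C)=C(Cl)N(C)C
Why: Acid chloride formation with an α-chloroenamine runs under neutral conditions without release of HCl, so the prenyl alkene is neither hydrochlorinated nor lactonised, and the centre has no α-hydrogen through which it could racemise or form a ketene.

Step 7
Reactants: 12 methyl (2S)-2-(chlorocarbonyl)-2,5-dimethylhex-4-enoate; 13 5-methylhexane-2,4-dione
Product: 15 methyl (2R)-2,8-dimethyl-2-(3-methylbut-2-en-1-yl)-3,5,7-trioxononanoate, via dilithium dianion 14 (not isolated)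
Conditions: 13 (2.2 equiv), LiN(iPr)2 (4.4 equiv, commercial solution), THF, 0 °C; then 12, −78 °C; cold 1 M HCl quench
Reagents that add atoms: lithium diisopropylamide, [Li+].CC(C)[N-]C(C)C (supplies only the lithium of 14)
Why: In this γ-acylation of a β-diketone dianion (Claisen-type acylation) the second deprotonation of 13 occurs at the methyl group and not at the isopropyl methine, the terminal carbanion of 14 is the most nucleophilic site, and at −78 °C it takes the acid chloride far faster than the equally hindered methyl ester, a chemoselectivity that transfers the configuration of 11 into the later ring because the former acid carbon ends next to C4 and the ester carbon next to C2.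

Step 8
Reactants: 15 methyl (2R)-2,8-dimethyl-2-(3-methylbut-2-en-1-yl)-3,5,7-trioxononanoate
Product: 16 (6R)-3,5-dihydroxy-6-methyl-6-(3-methylbut-2-en-1-yl)-2-(2-methylpropanoyl)cyclohexa-2,4-dien-1-one
Conditions: KOtBu (3 equiv), THF, 0 → 50 °C; then 1 M HCl to pH 3
Reagents that add atoms: none
Why: In this Dieckmann-type intramolecular Claisen condensation C6 of the dienolate of 15 attacks the ester carbon in a 6-exo-trig closure favoured by the gem-disubstituted carbon, the only other carbon nucleophile would give a four-membered ring, any O-acylated lactone is reopened by the alkoxide present, the strongly stabilised triketone enolate is the thermodynamic sink, and the quaternary centre is not touched.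

Step 9
Reactants: 7 N,N,N-trimethyl-1-[(1R,5R)-2-oxo-5-(prop-1-en-2-yl)cyclopentyl]methanaminium iodide; 16 (6R)-3,5-dihydroxy-6-methyl-6-(3-methylbut-2-en-1-yl)-2-(2-methylpropanoyl)cyclohexa-2,4-dien-1-one
Product: 18 (6R)-3,5-dihydroxy-6-methyl-6-(3-methylbut-2-en-1-yl)-2-(2-methylpropanoyl)-4-{[(1S,5R)-2-oxo-5-(prop-1-en-2-yl)cyclopentyl]methyl}cyclohexa-2,4-dien-1-one, via exo-methylene enone 17 (not isolated)
Conditions: K2CO3 (2.5 equiv), MeCN, rt; then 1 M HCl to pH 3
Reagents that add atoms: none
Why: E1cB loss of trimethylamine from the Mannich salt releases enone 17, which is taken at once by C4 of the enolate of 16, the only nucleophilic ring carbon still bearing hydrogen (Michael addition, the classical use of Mannich methiodides as vinyl ketone equivalents), so that C3 of the five-membered ring is preserved because 17 never accumulates, while the α-centre re-formed by protonation equilibrates through the enol in the basic medium to the more stable trans arrangement.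

Step 10
Reactants: 18 (6R)-3,5-dihydroxy-6-methyl-6-(3-methylbut-2-en-1-yl)-2-(2-methylpropanoyl)-4-{[(1S,5R)-2-oxo-5-(prop-1-en-2-yl)cyclopentyl]methyl}cyclohexa-2,4-dien-1-one
Product: 20 (6R)-3,5-dihydroxy-4-{[(1S,2R,5R)-2-hydroxy-2-methyl-5-(prop-1-en-2-yl)cyclopentyl]methyl}-6-methyl-6-(3-methylbut-2-en-1-yl)-2-(2-methylpropanoyl)cyclohexa-2,4-dien-1-one (CNP0261875.1), via bis(bromomagnesium) enolate 19 (not isolated)
Conditions: MeMgBr (2.1 equiv), THF, −78 °C; then premixed anhydrous CeCl3/MeMgBr (3 equiv each), THF, −78 → 0 °C; cold 0.5 M HCl to pH 3–4
Reagents that add atoms: methylmagnesium bromide, C[Mg]Br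
Why: In this organocerium 1,2-addition the first two equivalents of Grignard reagent remove both enol protons so that all four carbonyl groups of the six-membered ring are masked in bis-enolate 19, and the weakly basic methylcerium reagent then adds to the only free ketone without enolising it, from the face opposite the bulky C2 side chain as is usual for 2-substituted and trans-2,3-disubstituted cyclopentanones, which places OH cis to the linker and CH3 cis to isopropenyl.

Compound list
1 | 2-bromopropene | C=C(C)Br | starting material
2 | isopropenylmagnesium bromide | C=C(C)[Mg]Br | intermediate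
3 | cyclopent-2-en-1-one | O=C1C=CCC1 | starting material
4 | N,N-dimethylmethyleneiminium iodide | C=[N+](C)C.[I-] | starting material
5 | bromomagnesium (R)-3-(prop-1-en-2-yl)cyclopent-1-en-1-olate | C=C(C)[C@@H]1CCC(O[Mg]Br)=C1 | intermediate
6 | (2R,3R)-2-[(dimethylamino)methyl]-3-(prop-1-en-2-yl)cyclopentan-1-one | C=C(C)[C@@H]1CCC(=O)[C@H]1CN(C)C | intermediate
7 | N,N,N-trimethyl-1-[(1R,5R)-2-oxo-5-(prop-1-en-2-yl)cyclopentyl]methanaminium iodide | C=C(C)[C@@H]1CCC(=O)[C@H]1C[N+](C)(C)C.[I-] | intermediate
8 | dimethyl 2-methylpropanedioate | COC(=O)C(C)C(=O)OC | starting material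
9 | 1-bromo-3-methylbut-2-ene | CC(C)=CCBr | starting material
10 | dimethyl 2-methyl-2-(3-methylbut-2-en-1-yl)propanedioate | COC(=O)C(C)(CC=C(C)C)C(=O)OC | intermediate
11 | (2R)-2-(methoxycarbonyl)-2,5-dimethylhex-4-enoic acid | OC(=O)[C@@](C)(CC=C(C)C)C(=O)OC | intermediate
12 | methyl (2S)-2-(chlorocarbonyl)-2,5-dimethylhex-4-enoate | ClC(=O)[C@@](C)(CC=C(C)C)C(=O)OC | intermediate
13 | 5-methylhexane-2,4-dione | CC(=O)CC(=O)C(C)C | starting material
14 | dilithium 5-methylhexa-1,3-diene-2,4-diolate (1,3-dianion of 13) | [Li+].[Li+].C=C([O-])C=C([O-])C(C)C | intermediate
15 | methyl (2R)-2,8-dimethyl-2-(3-methylbut-2-en-1-yl)-3,5,7-trioxononanoate | CC(C)C(=O)CC(=O)CC(=O)[C@@](C)(CC=C(C)C)C(=O)OC | intermediate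
16 | (6R)-3,5-dihydroxy-6-methyl-6-(3-methylbut-2-en-1-yl)-2-(2-methylpropanoyl)cyclohexa-2,4-dien-1-one | C1=C(O)[C@@](C)(CC=C(C)C)C(=O)C(C(=O)C(C)C)=C1O | intermediate
17 | (S)-2-methylidene-3-(prop-1-en-2-yl)cyclopentan-1-one (same spatial arrangement at C3 as in 6) | C=C(C)[C@@H]1CCC(=O)C1=C | intermediate
18 | (6R)-3,5-dihydroxy-6-methyl-6-(3-methylbut-2-en-1-yl)-2-(2-methylpropanoyl)-4-{[(1S,5R)-2-oxo-5-(prop-1-en-2-yl)cyclopentyl]methyl}cyclohexa-2,4-dien-1-one | C=C(C)[C@@H]1CCC(=O)[C@H]1CC1=C(O)[C@@](C)(CC=C(C)C)C(=O)C(C(=O)C(C)C)=C1O | intermediate
19 | bis(bromomagnesium) 3,5-dienolate of 18 | C=C(C)[C@@H]1CCC(=O)[C@H]1CC1=C(O[Mg]Br)[C@@](C)(CC=C(C)C)C(=O)C(C(=O)C(C)C)=C1O[Mg]Br | intermediate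
20 | (6R)-3,5-dihydroxy-4-{[(1S,2R,5R)-2-hydroxy-2-methyl-5-(prop-1-en-2-yl)cyclopentyl]methyl}-6-methyl-6-(3-methylbut-2-en-1-yl)-2-(2-methylpropanoyl)cyclohexa-2,4-dien-1-one | C=C(C)[C@@H]1CC[C@@](C)(O)[C@H]1CC1=C(O)[C@@](C)(CC=C(C)C)C(=O)C(C(=O)C(C)C)=C1O | target

Total step count: 10.
Longest linear sequence: 7 steps (steps 4, 5, 6, 7, 8, 9, 10). The other branch has 5 steps (1, 2, 3, 9, 10).

Steps most likely to fail

1. Step 2.
- **Risk:** the catalyst may discriminate the faces of the small five-membered enone only incompletely with a vinylic Grignard reagent. Some 1,2-addition may compete. The sparingly soluble iminium salt may capture the enolate so slowly that proton transfer moves the enolate position and the enolate adds to enone still present.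
- **Fallback:** the two bond formations are separated. Setting out from enolate 5, generated as in step 2, Me3SiCl and Et3N are added at −78 °C in place of 4. This should give the regiodefined silyl enol ether (R)-trimethyl{[3-(prop-1-en-2-yl)cyclopent-1-en-1-yl]oxy}silane F1, a neutral compound that can be purified and whose enantiomeric purity can be measured. Treatment of F1 with 4 in CH2Cl2 at room temperature (aminomethylation of a silyl enol ether, a Mukaiyama-type Mannich reaction) followed by a basic work-up comes back to the route at 6.
- **Residual antipode:** it can be removed by recrystallising 7 and, as a diastereomer, after step 9.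

2. Step 5.
- **Risk:** the selection between the two enantiotopic esters may be low or inverted, because prenyl lies near the chain length at which the esterase changes its preference.
- **Fallback:** classical resolution. Setting out from 10, one ester is saponified with KOH (1 equiv) in MeOH to give racemic 2-(methoxycarbonyl)-2,5-dimethylhex-4-enoic acid F2. Crystallisation with 1-phenylethylamine, using the enantiomer that gives the less soluble salt of the R acid, should give 1-phenylethylammonium (2R)-2-(methoxycarbonyl)-2,5-dimethylhex-4-enoate F3. Dilute HCl then releases the acid, and the route is rejoined at 11.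

3. Step 10.
- **Risk:** the polymetallated substrate may precipitate, enolisation may compete with addition, or the facial bias may be insufficient because the attacked face carries the C3 isopropenyl group.
- **Fallback:** the methyl carbon is brought in as a methylene unit and then reduced. Setting out from 18, both enols are deprotonated with NaH in DMSO/THF, a medium that keeps the salt in solution. Dimethylsulfonium methylide (trimethylsulfonium iodide, NaH) is then added (Corey–Chaykovsky epoxidation). Attack anti to the side chain should give the spiro-epoxide (6R)-3,5-dihydroxy-6-methyl-6-(3-methylbut-2-en-1-yl)-2-(2-methylpropanoyl)-4-{[(3R,4S,5R)-5-(prop-1-en-2-yl)-1-oxaspiro[2.4]heptan-4-yl]methyl}cyclohexa-2,4-dien-1-one F4. LiEt3BH in THF opens the epoxide at its CH2 terminus, and a mild acidic work-up comes back to the route at 20.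

Further compounds
F1 | step 2 | (R)-trimethyl{[3-(prop-1-en-2-yl)cyclopent-1-en-1-yl]oxy}silane | C=C(C)[C@@H]1CCC(O[Si](C)(C)C)=C1
F2 | step 5 | racemic 2-(methoxycarbonyl)-2,5-dimethylhex-4-enoic acid | COC(=O)C(C)(CC=C(C)C)C(=O)O
F3 | step 5 | 1-phenylethylammonium (2R)-2-(methoxycarbonyl)-2,5-dimethylhex-4-enoate (the structure does not show the hand of the amine) | [O-]C(=O)[C@@](C)(CC=C(C)C)C(=O)OC.CC([NH3+])c1ccccc1
F4 | step 10 | (6R)-3,5-dihydroxy-6-methyl-6-(3-methylbut-2-en-1-yl)-2-(2-methylpropanoyl)-4-{[(3R,4S,5R)-5-(prop-1-en-2-yl)-1-oxaspiro[2.4]heptan-4-yl]methyl}cyclohexa-2,4-dien-1-one | C=C(C)[C@@H]1CC[C@@]2(OC2)[C@H]1CC1=C(O)[C@@](C)(CC=C(C)C)C(=O)C(C(=O)C(C)C)=C1O
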